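## The problem

The target is a (2S)-flavanone. A dihydropyranone ring C is fused to ring A along C4a–C8a and carries a 4-hydroxyphenyl ring B at C2. Ring A is hexasubstituted: oxygens at C5, C7 and C8a alternate with carbons at C4a (the C4 carbonyl), C6 (the (2R)-2-hydroxy-3-methylbut-3-enyl chain) and C8 (prenyl). The two stereocentres, C2 and the side-chain carbinol, are separated by a planar arene and cannot influence each other, so each must be set independently by a catalyst or a stereospecific reaction. The functionality is fragile. Base opens ring C by retro-oxa-Michael reaction to the chalcone and racemises C2, more easily once the 4'-hydroxyl is free (quinone methide). Acid cyclises a prenyl group onto a neighbouring phenol and ionises the isopropenyl carbinol. Three alkenes exclude hydrogenolysis and strong oxidants. The central difficulty is to distinguish the C8a oxygen from the C5 oxygen: both flank C4a and differ only in their other neighbour (prenyl at C8, side chain at C6). The alternating 1,3,5-oxygen pattern is what a vinylketene–ynol ether benzannulation delivers, with each oxygen arriving in a different form: C8a–O from the ketene carbonyl as a free hydroxyl, C7–O from the ynol ether, C5–O from C3 of a cyclobutenone. C4a is left as the only C–H.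

## Retrosynthesis

**Protecting-group endgame (30 ⇐ 29 ⇐ 28).** No skeletal bond is cut. The three oxygens of the ring A side (C5–O, C7–O, carbinol) are carried as silyl ethers so that one buffered fluoride treatment of 28 releases them without strong acid or base. Ring B is carried as an aryl acetate, removed last from 29 under neutral methanolysis. The acetate is chosen over a silyl ether because an electron-poor ring B resists benzylic ionisation in the two steps that expose C2 (etherification, acylation).

**C4–C4a (28 ⇐ 26).** Cutting the aryl ketone bond opens ring C to the (S)-3-aryloxy-3-arylpropanoic acid 26. This cut is preferred to O1–C2 at this stage because the closure does not touch C2, and because C4a is the only unsubstituted carbon of a ring activated by three oxygens, so the acylation has no regiochemical choice. The forward reaction must be fast at low temperature, since silyl ethers and two acid-sensitive alkenes are present.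

**O1–C2 (26 ⇐ 25 ⇐ 17 + 24).** Cutting the benzylic ether gives phenol 17 and the (R)-β-hydroxy ester 24. A Mitsunobu reaction forms the bond with inversion, so C2 is bought as a catalytically made secondary alcohol and not created on the crowded flavanone. The allyl ester of 25 is released to 26 by zerovalent palladium under neutral conditions, which spares the aryl acetate and the β-aryloxy acid. The forward reaction needs the C8a hydroxyl of 17 to be the only free phenol.

**C8–C8a and C6–C7 (17 ⇐ 7 + 12): the key cut.** Ring A is taken apart into cyclobutenone 7 (C4a, C5, C6, C8a and the side chain) and siloxyalkyne 12 (C7, C8 and the prenyl group).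
- Against stepwise substitution of a phloroglucinol, this cut assigns every substituent by mechanism and delivers exactly the C8a hydroxyl free.
- The precursors are far simpler: a four-membered ring with one stereocentre and an achiral ynol ether.
- The C5 oxygen is carried on 7 as a triisopropylsilyl enol ether, not as an alkyl or acetal vinylogous ester. This makes 7 available in one step from a siloxyalkyne and ketene, and lets C5–O fall in the same fluoride step as C7–O, so no acidic acetal cleavage is needed next to the prenyl phenol.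
- The forward reaction must open a donor-substituted cyclobutenone thermally and combine the vinylketene with 12 in one regiochemical sense.

**Cyclobutenone (7 ⇐ 6 ⇐ 4 ⇐ 3 ⇐ 1 + 2).** The four-membered ring is cut into ketene and siloxyalkyne 6, which comes from terminal alkyne 4 by acetylide oxidation and O-silylation. Alkyne 4 is the TBS ether of homopropargylic alcohol 3. The carbinol C–C bond of 3 is cut to methacrolein 1 and allenylboronate 2, so the side-chain stereocentre is set in the first step by a catalytic asymmetric propargylation. This is shorter than the epoxide alternative (epoxidation, resolution, acetylide opening), which is kept as a fallback.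

**Siloxyalkyne (12 ⇐ 10 ⇐ 8 + 9).** The ynol ether oxygen is introduced by oxidation of the acetylide of enyne 10. The C–C bond between the propargylic and allylic carbons of 10 is cut to prenyl bromide 8 and ethynylmagnesium bromide 9.

**Ring B fragment (24 ⇐ 23 ⇐ 21 ⇐ 18 + 19, with 22).** The carbinol of 24 comes from β-keto ester 23 by asymmetric transfer hydrogenation. The keto ester is cut at the acyl–CH2 bond to 4-acetoxybenzoic acid 18 and Meldrum's acid 19, with allyl alcohol 22 supplying the ester. The acyl Meldrum's acid 21 allows ester formation without base, which the aryl acetate requires.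

## Roads not taken

**Alternative 1:** The strategic cut is C4–C4a alone. The acid A2, a (3S)-3-aryloxy-3-arylpropanoic acid with three TBS ethers and the ring B acetate, is activated as a mixed anhydride and acylates C4a to give flavanone A1.
- Merits: the closure is thoroughly precedented, does not touch C2, and has only one position to attack. As a key step it is more certain than a benzannulation with an oxygenated cyclobutenone, and this is a real advantage.
- Weak points: the plan assumes a ring A phenol with the C8a hydroxyl free and the C5 hydroxyl masked, which is the unsolved part. C-alkylation of phloroglucinols does not distinguish the two oxygens flanking C4a, and three neighbouring TBS ethers invite silyl migration and loss under the acidic closure.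
- Comparison: the chosen plan adopts this closure as step 13, so the two are equal for ring C. The chosen plan accepts a less certain step 7, placed early on inexpensive material, and in return obtains ring A with its oxygens already differentiated.

**Alternative 2:** The cut is C4a–C5. Ring C is made first as the (2S)-dihydropyranone A4, which carries the C5–C8 carbons as a 2,4-disubstituted 3-oxo ester chain on the future C8a. Soft enolisation (a magnesium Lewis acid and a tertiary amine) lets C4a attack the ester and, after loss of methanol, gives the 5,7-dihydroxyflavanone A3.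
- Merits: it is biomimetic. O1 is already in ring C, so the oxygen-differentiation problem disappears, and C5–OH and C7–OH emerge free. C2 is set early, and no late Mitsunobu or acidic acylation is needed. In these respects it is better than the chosen plan.
- Weak points: A4 is a doubly branched, epimerisable polycarbonyl chain that needs several linear C–C bond formations. The nucleophile is the α-carbon of a vinylogous ester, which is weakly reactive, and O-cyclisation to a pyrone competes. The basic conditions can open the dihydropyranone by β-elimination at C2–O1 and racemise it. The ring B acetal must finally be removed with acid next to the prenyl phenol.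
- Comparison: the chosen plan sets convergence (three fragments of two to four steps) and a pericyclic ring construction with mechanistically fixed regiochemistry against the elegance of alternative 2.

**Alternative 3:** The cuts are C3–C4 and O1–C2. Salicylaldehyde A6, trimethyl orthoformate A8 and 4-(silyloxy)styrene A7 combine under a chiral BINOL-derived phosphoric acid. The methoxy ortho-quinone methide adds the styrene to give the (2S)-2,4-cis-4-methoxyflavan A5.
- Merits: ring C and C2 are formed in one catalytic asymmetric step from a simple styrene. This is more convergent for ring C than etherification–acylation, and chirality is catalytic at the point of use.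
- Weak points: A5 is at the wrong oxidation level, so the C4 ether must be converted to the ketone in the presence of a prenylated, electron-rich ring. The quinone methide must form from a hexasubstituted aldehyde flanked by a bulky silyl ether, and the acid catalyst can cyclise the prenyl group onto the free phenol. A6 itself needs the same differentiated ring A plus a formylation.
- Comparison: alternative 3 would shorten ring C construction if A6 were available. The chosen plan makes the ring A that A6 requires, and uses a stereospecific inversion of a catalytically made alcohol rather than enantioselection on the crowded substrate.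

Key step: step 7

## Route

Remark: ketene is generated from acetone by pyrolysis and used as a gas.
Remark: the facial sense of (R)-TRIP with methacrolein is assumed to be that established for aryl aldehydes (Re-face attack), to be confirmed on 3.

Step 1
Reactants: 1 methacrolein (2-methylprop-2-enal); 2 allenylboronic acid pinacol ester (4,4,5,5-tetramethyl-2-(propa-1,2-dienyl)-1,3,2-dioxaborolane)
Product: 3 (3R)-2-methylhex-1-en-5-yn-3-ol
Conditions: (R)-3,3'-bis(2,4,6-triisopropylphenyl)-1,1'-binaphthyl-2,2'-diyl hydrogen phosphate [(R)-TRIP] (10 mol %), 4 Å MS, toluene, −20 °C; aqueous work-up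
Reagents that add atoms: none
Why: Chiral phosphoric acid-catalysed asymmetric propargylation of an aldehyde with an allenylboronate through a closed six-membered transition state (allenyl-to-propargyl transposition). The catalyst binds the boronate oxygen and the formyl C–H and should direct attack to the Re face of the enal, which gives the R carbinol (isopropenyl outranks propargyl); configuration and ee are to be checked by Mosher ester analysis.

Step 2
Reactants: 3 (3R)-2-methylhex-1-en-5-yn-3-ol
Product: 4 tert-butyldimethyl{[(3R)-2-methylhex-1-en-5-yn-3-yl]oxy}silane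
Conditions: TBSCl, imidazole, DMF, 0 °C → rt
Reagents that add atoms: tert-butyldimethylsilyl chloride (TBSCl), CC(C)(C)[Si](C)(C)Cl
Why: Standard silylation of a secondary alcohol; the TBS ether survives the organolithium, thermal, Mitsunobu and palladium steps and is removed by fluoride at the end.

Step 3
Reactants: 4 tert-butyldimethyl{[(3R)-2-methylhex-1-en-5-yn-3-yl]oxy}silane
Product: 6 (4R)-4-(tert-butyldimethylsilyloxy)-5-methyl-1-(triisopropylsilyloxy)hex-5-en-1-yne, via lithium ynolate 5 (not isolated)
Conditions: n-BuLi, THF, −78 °C; t-BuOOLi (from t-BuOOH, LiHMDS), −78 → 0 °C; TIPSOTf, −78 → 0 °C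
Reagents that add atoms: tert-butyl hydroperoxide, CC(C)(C)OO; triisopropylsilyl trifluoromethanesulfonate (TIPSOTf), CC(C)[Si](OS(=O)(=O)C(F)(F)F)(C(C)C)C(C)C
Why: Oxidation of a lithium acetylide by lithium tert-butyl peroxide (oxygen transfer with loss of tert-butoxide) gives ynolate 5, which the bulky silyl triflate captures on oxygen; triisopropylsilyl ynol ethers are the isolable members of this class. The silyl ether and the isolated alkene are inert to the peroxide anion.

Step 4
Reactants: 6 (4R)-4-(tert-butyldimethylsilyloxy)-5-methyl-1-(triisopropylsilyloxy)hex-5-en-1-yne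
Product: 7 2-[(2R)-2-(tert-butyldimethylsilyloxy)-3-methylbut-3-enyl]-3-(triisopropylsilyloxy)cyclobut-2-en-1-one
Conditions: ketene (excess), CH2Cl2, 0 °C → rt
Reagents that add atoms: ketene, C=C=O
Why: Regiospecific [2+2] cycloaddition of a siloxyalkyne with ketene: the carbon β to oxygen attacks the ketene carbonyl carbon, so the chain ends on C2 and the siloxy group on C3 of the cyclobutenone. The isolated alkene does not react with ketene at this temperature; 7 is a vinylogous silyl ester, to be purified on deactivated silica and used promptly.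

Step 5
Reactants: 8 prenyl bromide (1-bromo-3-methylbut-2-ene); 9 ethynylmagnesium bromide
Product: 10 5-methylhex-4-en-1-yne
Conditions: CuCl (5 mol %), THF, 0 → 50 °C
Reagents that add atoms: none
Why: Copper-catalysed coupling of an alkynyl Grignard reagent with an allylic bromide; substitution at the unhindered primary terminus (SN2 over SN2') gives the skipped enyne. The product is volatile and is isolated by careful distillation.

Step 6
Reactants: 10 5-methylhex-4-en-1-yne
Product: 12 triisopropyl(5-methylhex-4-en-1-ynyloxy)silane, via lithium ynolate 11 (not isolated)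
Conditions: n-BuLi, THF, −78 °C; t-BuOOLi (from t-BuOOH, LiHMDS), −78 → 0 °C; TIPSOTf, −78 → 0 °C
Reagents that add atoms: tert-butyl hydroperoxide, CC(C)(C)OO; triisopropylsilyl trifluoromethanesulfonate (TIPSOTf), CC(C)[Si](OS(=O)(=O)C(F)(F)F)(C(C)C)C(C)C
Why: Same acetylide oxidation and O-silylation as in step 3. The terminal C–H is far more acidic than the doubly activated CH2, so deprotonation at low temperature does not isomerise the enyne.

Step 7
Reactants: 7 2-[(2R)-2-(tert-butyldimethylsilyloxy)-3-methylbut-3-enyl]-3-(triisopropylsilyloxy)cyclobut-2-en-1-one; 12 triisopropyl(5-methylhex-4-en-1-ynyloxy)silane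
Product: 17 4-[(2R)-2-(tert-butyldimethylsilyloxy)-3-methylbut-3-enyl]-2-(3-methylbut-2-enyl)-3,5-bis(triisopropylsilyloxy)phenol, via vinylketene 13 (not isolated), via vinylcyclobutenone 14 (not isolated), via dienylketene 15 (not isolated), via cyclohexadienone 16 (not isolated)
Conditions: 12 (2 equiv), toluene, 80 °C then 110 °C, sealed tube
Reagents that add atoms: none
Why: Danheiser benzannulation with a siloxyalkyne as ketenophile. Heating opens 7 by 4π electrocyclic cleavage of the C1–C4 bond to vinylketene 13; the nucleophilic, prenyl-bearing carbon of 12 adds to the ketene carbonyl carbon in a [2+2] cycloaddition to give 14, which opens again (4π) to dienylketene 15. Ring A then closes by 6π electrocyclisation to the six-membered carbocycle 16, which tautomerises to phenol 17. The closest known reaction type is the thermal benzannulation of alkyl-substituted cyclobutenones with triisopropylsiloxyalkynes to resorcinol monosilyl ethers; the 3-siloxy group on 7 is the extension. No stereocentre is formed, and the side-chain carbinol, remote from every reacting atom, is carried through unchanged. The step needs regioselectivity, secured by the polarisation of the siloxyalkyne (C8 bonds to the ketene carbon and ends next to the free hydroxyl), and chemoselectivity for the ynol ether over the three alkenes, secured by its much higher nucleophilicity. Dienylketene geometries that cannot cyclise return through 14 because the ring opening is reversible. The excess of 12 keeps 17 from being acylated by 13.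

Step 8
Reactants: 18 4-acetoxybenzoic acid; 19 Meldrum's acid (2,2-dimethyl-1,3-dioxane-4,6-dione)
Product: 21 5-[(4-acetoxyphenyl)(hydroxy)methylidene]-2,2-dimethyl-1,3-dioxane-4,6-dione, via 4-acetoxybenzoyl chloride 20 (not isolated)
Conditions: (COCl)2, DMF (cat.), CH2Cl2, rt; evaporate; 19, pyridine, CH2Cl2, 0 °C → rt
Reagents that add atoms: none
Why: C-Acylation of Meldrum's acid by an acid chloride with pyridine is the standard entry to β-keto esters; the aryl acetate is indifferent to oxalyl chloride and to pyridine at this temperature.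

Step 9
Reactants: 21 5-[(4-acetoxyphenyl)(hydroxy)methylidene]-2,2-dimethyl-1,3-dioxane-4,6-dione; 22 allyl alcohol
Product: 23 allyl 3-(4-acetoxyphenyl)-3-oxopropanoate
Conditions: toluene, 90 °C
Reagents that add atoms: none
Why: Thermal fragmentation of the acyl Meldrum's acid to an acylketene (loss of acetone and CO2) and capture by the alcohol; no acid or base is present, so the aryl acetate is not transesterified.

Step 10
Reactants: 23 allyl 3-(4-acetoxyphenyl)-3-oxopropanoate
Product: 24 allyl (3R)-3-(4-acetoxyphenyl)-3-hydroxypropanoate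
Conditions: RuCl(p-cymene)[(R,R)-TsDPEN] (1 mol %), HCO2H/Et3N (5:2), EtOAc, rt
Reagents that add atoms: none
Why: Noyori–Ikariya asymmetric transfer hydrogenation of an aryl ketone; hydride and proton are delivered in an outer-sphere six-membered transition state with the aryl group held against the cymene ligand, and the (R,R) catalyst gives the R alcohol as with acetophenone (aryl outranks CH2CO2R, so the descriptor is the same). The catalyst does not reduce or isomerise the allyl ester, which hydrogen gas with a bisphosphine catalyst would.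

Step 11
Reactants: 17 4-[(2R)-2-(tert-butyldimethylsilyloxy)-3-methylbut-3-enyl]-2-(3-methylbut-2-enyl)-3,5-bis(triisopropylsilyloxy)phenol; 24 allyl (3R)-3-(4-acetoxyphenyl)-3-hydroxypropanoate
Product: 25 allyl (3S)-3-(4-acetoxyphenyl)-3-{4-[(2R)-2-(tert-butyldimethylsilyloxy)-3-methylbut-3-enyl]-2-(3-methylbut-2-enyl)-3,5-bis(triisopropylsilyloxy)phenoxy}propanoate
Conditions: PPh3, DIAD, toluene, 0 °C → rt
Reagents that add atoms: none
Why: Mitsunobu etherification of a phenol with a secondary benzylic alcohol; SN2 displacement of the oxyphosphonium group inverts the carbinol, so the R alcohol gives the S ether (the future O1–C2 bond). The electron-poor 4-acetoxyphenyl group disfavours ionisation at the benzylic carbon, and 17 has a single ortho substituent and normal phenol acidity.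

Step 12
Reactants: 25 allyl (3S)-3-(4-acetoxyphenyl)-3-{4-[(2R)-2-(tert-butyldimethylsilyloxy)-3-methylbut-3-enyl]-2-(3-methylbut-2-enyl)-3,5-bis(triisopropylsilyloxy)phenoxy}propanoate
Product: 26 (3S)-3-(4-acetoxyphenyl)-3-{4-[(2R)-2-(tert-butyldimethylsilyloxy)-3-methylbut-3-enyl]-2-(3-methylbut-2-enyl)-3,5-bis(triisopropylsilyloxy)phenoxy}propanoic acid
Conditions: Pd(PPh3)4 (5 mol %), N-methylaniline, THF, rt
Reagents that add atoms: none
Why: Tsuji–Trost deallylation: zerovalent palladium ionises the allyl ester and the weakly nucleophilic amine takes up the allyl group. The neutral conditions leave the aryl acetate, the silyl ethers and the base-sensitive β-aryloxy acid untouched.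

Step 13
Reactants: 26 (3S)-3-(4-acetoxyphenyl)-3-{4-[(2R)-2-(tert-butyldimethylsilyloxy)-3-methylbut-3-enyl]-2-(3-methylbut-2-enyl)-3,5-bis(triisopropylsilyloxy)phenoxy}propanoic acid
Product: 28 (2S)-2-(4-acetoxyphenyl)-6-[(2R)-2-(tert-butyldimethylsilyloxy)-3-methylbut-3-enyl]-8-(3-methylbut-2-enyl)-5,7-bis(triisopropylsilyloxy)chroman-4-one, via mixed trifluoroacetic anhydride 27 (not isolated)
Conditions: TFAA, CH2Cl2, −20 → 0 °C; aq. NaHCO3
Reagents that add atoms: none
Why: Intramolecular Friedel–Crafts acylation through the mixed anhydride 27, the standard closure of 3-aryloxypropanoic acids to chroman-4-ones; the six-membered ring closes onto C4a, the only free position of a ring activated by three oxygens. C2 is not involved and its benzylic C–O bond is deactivated toward ionisation by the acetoxy group; the high nucleophilicity of ring A should allow low temperature and short contact with the trifluoroacetic acid formed.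

Step 14
Reactants: 28 (2S)-2-(4-acetoxyphenyl)-6-[(2R)-2-(tert-butyldimethylsilyloxy)-3-methylbut-3-enyl]-8-(3-methylbut-2-enyl)-5,7-bis(triisopropylsilyloxy)chroman-4-one
Product: 29 (2S)-2-(4-acetoxyphenyl)-5,7-dihydroxy-6-[(2R)-2-hydroxy-3-methylbut-3-enyl]-8-(3-methylbut-2-enyl)chroman-4-one
Conditions: TBAF, AcOH (1:1), THF, 0 °C → rt
Reagents that add atoms: none
Why: Fluoride-mediated desilylation buffered with acetic acid should remove the two aryl triisopropylsilyl ethers (activated as ortho- and para-acyl phenol ethers) and the secondary TBS ether without free phenoxide or alkoxide base, which would open ring C to the chalcone and racemise C2. Any loss of the aryl acetate here only anticipates step 15.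

Step 15
Reactants: 29 (2S)-2-(4-acetoxyphenyl)-5,7-dihydroxy-6-[(2R)-2-hydroxy-3-methylbut-3-enyl]-8-(3-methylbut-2-enyl)chroman-4-one
Product: 30 (2S)-5,7-dihydroxy-6-[(2R)-2-hydroxy-3-methylbut-3-enyl]-2-(4-hydroxyphenyl)-8-(3-methylbut-2-enyl)chroman-4-one
Conditions: NH4OAc, MeOH/H2O (4:1), rt
Reagents that add atoms: none
Why: Neutral methanolysis of a phenolic acetate catalysed by ammonium acetate; the ketone, the alkenes and both stereocentres are unaffected, and the near-neutral pH avoids chalcone or quinone methide formation from the 4'-hydroxyflavanone.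

## Compound list

1 | methacrolein (2-methylprop-2-enal) | CC(=C)C=O | starting material
2 | allenylboronic acid pinacol ester | C=C=CB1OC(C)(C)C(C)(C)O1 | starting material
3 | (3R)-2-methylhex-1-en-5-yn-3-ol | C=C(C)[C@H](O)CC#C | intermediate
4 | tert-butyldimethyl{[(3R)-2-methylhex-1-en-5-yn-3-yl]oxy}silane | C=C(C)[C@H](O[Si](C)(C)C(C)(C)C)CC#C | intermediate
5 | lithium (4R)-4-(tert-butyldimethylsilyloxy)-5-methylhex-5-en-1-yn-1-olate | C=C(C)[C@H](O[Si](C)(C)C(C)(C)C)CC#CO[Li] | intermediate
6 | (4R)-4-(tert-butyldimethylsilyloxy)-5-methyl-1-(triisopropylsilyloxy)hex-5-en-1-yne | C=C(C)[C@H](O[Si](C)(C)C(C)(C)C)CC#CO[Si](C(C)C)(C(C)C)C(C)C | intermediate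
7 | 2-[(2R)-2-(tert-butyldimethylsilyloxy)-3-methylbut-3-enyl]-3-(triisopropylsilyloxy)cyclobut-2-en-1-one | C=C(C)[C@H](O[Si](C)(C)C(C)(C)C)CC1=C(O[Si](C(C)C)(C(C)C)C(C)C)CC1=O | intermediate
8 | prenyl bromide (1-bromo-3-methylbut-2-ene) | CC(C)=CCBr | starting material
9 | ethynylmagnesium bromide | C#C[Mg]Br | starting material
10 | 5-methylhex-4-en-1-yne | CC(C)=CCC#C | intermediate
11 | lithium 5-methylhex-4-en-1-yn-1-olate | CC(C)=CCC#CO[Li] | intermediate
12 | triisopropyl(5-methylhex-4-en-1-ynyloxy)silane | CC(C)=CCC#CO[Si](C(C)C)(C(C)C)C(C)C | intermediate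
13 | (4R)-4-(tert-butyldimethylsilyloxy)-5-methyl-2-[1-(triisopropylsilyloxy)ethenyl]hexa-1,5-dien-1-one (vinylketene) | C=C(C)[C@H](O[Si](C)(C)C(C)(C)C)CC(=C=O)C(=C)O[Si](C(C)C)(C(C)C)C(C)C | intermediate
14 | 4-[(2R)-2-(tert-butyldimethylsilyloxy)-3-methylbut-3-enyl]-2-(3-methylbut-2-enyl)-3-(triisopropylsilyloxy)-4-[1-(triisopropylsilyloxy)ethenyl]cyclobut-2-en-1-one (either configuration at C4) | C=C(C)[C@H](O[Si](C)(C)C(C)(C)C)CC1(C(=C)O[Si](C(C)C)(C(C)C)C(C)C)C(=O)C(CC=C(C)C)=C1O[Si](C(C)C)(C(C)C)C(C)C | intermediate
15 | dienylketene, 4-[(2R)-2-(tert-butyldimethylsilyloxy)-3-methylbut-3-enyl]-2-(3-methylbut-2-enyl)-3,5-bis(triisopropylsilyloxy)hexa-1,3,5-trien-1-one (ketenyl and siloxyvinyl groups cis) | C=C(C)[C@H](O[Si](C)(C)C(C)(C)C)C/C(C(=C)O[Si](C(C)C)(C(C)C)C(C)C)=C(\O[Si](C(C)C)(C(C)C)C(C)C)C(CC=C(C)C)=C=O | intermediate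
16 | 4-[(2R)-2-(tert-butyldimethylsilyloxy)-3-methylbut-3-enyl]-2-(3-methylbut-2-enyl)-3,5-bis(triisopropylsilyloxy)cyclohexa-2,4-dien-1-one | C=C(C)[C@H](O[Si](C)(C)C(C)(C)C)CC1=C(O[Si](C(C)C)(C(C)C)C(C)C)CC(=O)C(CC=C(C)C)=C1O[Si](C(C)C)(C(C)C)C(C)C | intermediate
17 | 4-[(2R)-2-(tert-butyldimethylsilyloxy)-3-methylbut-3-enyl]-2-(3-methylbut-2-enyl)-3,5-bis(triisopropylsilyloxy)phenol | C=C(C)[C@H](O[Si](C)(C)C(C)(C)C)Cc1c(O[Si](C(C)C)(C(C)C)C(C)C)c(CC=C(C)C)c(O)cc1O[Si](C(C)C)(C(C)C)C(C)C | intermediate
18 | 4-acetoxybenzoic acid | CC(=O)Oc1ccc(cc1)C(=O)O | starting material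
19 | Meldrum's acid (2,2-dimethyl-1,3-dioxane-4,6-dione) | CC1(C)OC(=O)CC(=O)O1 | starting material
20 | 4-acetoxybenzoyl chloride | CC(=O)Oc1ccc(cc1)C(Cl)=O | intermediate
21 | 5-[(4-acetoxyphenyl)(hydroxy)methylidene]-2,2-dimethyl-1,3-dioxane-4,6-dione | CC(=O)Oc1ccc(cc1)C(O)=C1C(=O)OC(C)(C)OC1=O | intermediate
22 | allyl alcohol | C=CCO | starting material
23 | allyl 3-(4-acetoxyphenyl)-3-oxopropanoate | C=CCOC(=O)CC(=O)c1ccc(OC(C)=O)cc1 | intermediate
24 | allyl (3R)-3-(4-acetoxyphenyl)-3-hydroxypropanoate | C=CCOC(=O)C[C@@H](O)c1ccc(OC(C)=O)cc1 | intermediate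
25 | allyl (3S)-3-(4-acetoxyphenyl)-3-{4-[(2R)-2-(tert-butyldimethylsilyloxy)-3-methylbut-3-enyl]-2-(3-methylbut-2-enyl)-3,5-bis(triisopropylsilyloxy)phenoxy}propanoate | C=C(C)[C@H](O[Si](C)(C)C(C)(C)C)Cc1c(O[Si](C(C)C)(C(C)C)C(C)C)c(CC=C(C)C)c(O[C@@H](CC(=O)OCC=C)c2ccc(OC(C)=O)cc2)cc1O[Si](C(C)C)(C(C)C)C(C)C | intermediate
26 | (3S)-3-(4-acetoxyphenyl)-3-{4-[(2R)-2-(tert-butyldimethylsilyloxy)-3-methylbut-3-enyl]-2-(3-methylbut-2-enyl)-3,5-bis(triisopropylsilyloxy)phenoxy}propanoic acid | C=C(C)[C@H](O[Si](C)(C)C(C)(C)C)Cc1c(O[Si](C(C)C)(C(C)C)C(C)C)c(CC=C(C)C)c(O[C@@H](CC(=O)O)c2ccc(OC(C)=O)cc2)cc1O[Si](C(C)C)(C(C)C)C(C)C | intermediate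
27 | mixed anhydride of 26 with trifluoroacetic acid | C=C(C)[C@H](O[Si](C)(C)C(C)(C)C)Cc1c(O[Si](C(C)C)(C(C)C)C(C)C)c(CC=C(C)C)c(O[C@@H](CC(=O)OC(=O)C(F)(F)F)c2ccc(OC(C)=O)cc2)cc1O[Si](C(C)C)(C(C)C)C(C)C | intermediate
28 | (2S)-2-(4-acetoxyphenyl)-6-[(2R)-2-(tert-butyldimethylsilyloxy)-3-methylbut-3-enyl]-8-(3-methylbut-2-enyl)-5,7-bis(triisopropylsilyloxy)chroman-4-one | C=C(C)[C@H](O[Si](C)(C)C(C)(C)C)Cc1c(O[Si](C(C)C)(C(C)C)C(C)C)c(CC=C(C)C)c2c(c1O[Si](C(C)C)(C(C)C)C(C)C)C(=O)C[C@@H](c1ccc(OC(C)=O)cc1)O2 | intermediate
29 | (2S)-2-(4-acetoxyphenyl)-5,7-dihydroxy-6-[(2R)-2-hydroxy-3-methylbut-3-enyl]-8-(3-methylbut-2-enyl)chroman-4-one | C=C(C)[C@H](O)Cc1c(O)c(CC=C(C)C)c2c(c1O)C(=O)C[C@@H](c1ccc(OC(C)=O)cc1)O2 | intermediate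
30 | (2S)-5,7-dihydroxy-6-[(2R)-2-hydroxy-3-methylbut-3-enyl]-2-(4-hydroxyphenyl)-8-(3-methylbut-2-enyl)chroman-4-one | C=C(C)[C@H](O)Cc1c(O)c(CC=C(C)C)c2c(c1O)C(=O)C[C@@H](c1ccc(O)cc1)O2 | target

## Step count and risks

Total steps: 15. Longest linear sequence: 10 (steps 1, 2, 3, 4, 7, 11, 12, 13, 14, 15). The siloxyalkyne branch has 2 steps (5, 6) and the ring B branch 3 steps (8, 9, 10).

**Step 7 (key step).** The electrocyclic opening of 7 is slowed by vinylogous-ester stabilisation. At the temperature then needed, the silyl enol ether may transfer or lose its silyl group, or 12 may isomerise to a silylketene, before the cascade is complete. Acylation of the product phenol by 13 and stalling at 14 are lesser concerns. The fallback carries the C5 oxygen as an acetal-type vinylogous ester, which has no labile O–Si bond and tolerates harder heating. It sets out from 7. Selective cleavage of the vinylogous silyl ester (Et3N·3HF, THF, 0 °C) gives 2-[(2R)-2-(tert-butyldimethylsilyloxy)-3-methylbut-3-enyl]-3-hydroxycyclobut-2-en-1-one F1. O-alkylation of this symmetrical 1,3-dione enol (MOMCl, i-Pr2NEt) gives the 3-(methoxymethoxy)cyclobutenone F2. Heating F2 with 12 as in step 7 should give the phenol F3, with free C8a hydroxyl, C7 silyl ether and C5 acetal. The conditions of steps 11, 12 and 13 then lead through the allyl ester F4 and the acid F5 to the 5-(methoxymethoxy)flavanone F6. The acetal next to the C4 carbonyl is removed with ZnBr2 and n-PrSH (CH2Cl2, 0 °C) to give the 5-hydroxyflavanone F7. The conditions of step 14 applied to F7 return the route at 29.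

**Step 11.** The activated carbinol may eliminate toward the conjugated cinnamate (the C3 hydrogens are acidified by the ester), which a hindered, weakly acidic phenol favours. Partial ionisation at the benzylic carbon would erode the ee. The fallback replaces the oxyphosphonium electrophile by a strained lactone. It sets out from 24. Deallylation (Pd(PPh3)4, N-methylaniline) gives (3R)-3-(4-acetoxyphenyl)-3-hydroxypropanoic acid F8. Carboxyl activation (PhSO2Cl, pyridine, 0 °C) closes it with retention to (4R)-4-(4-acetoxyphenyl)oxetan-2-one F9. The potassium salt of 17 opens F9 at the benzylic carbon (SN2, alkyl–oxygen cleavage, inversion) and, after acidification, gives 26 directly, where the route is rejoined. Steps 11 and 12 are bypassed.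

**Step 13.** Acid-induced processes may outrun the acylation: trifluoroacetic acid may add to the prenyl or isopropenyl alkene, remove the allylic TBS ether, or ionise the C2–O bond. The fallback builds ring C without acid and sets C2 by catalyst control. It sets out from 17.
- Magnesium-mediated ortho-formylation (MgCl2, Et3N, paraformaldehyde, MeCN, reflux) gives the salicylaldehyde F10.
- Addition of 9 (excess, THF, 0 °C) gives the propargylic alcohol F11.
- Oxidation with MnO2 gives the ynone F12.
- Amine-mediated 6-endo cyclisation (Et2NH, EtOH, then silica) gives the chromone F13.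
- Asymmetric conjugate addition of 4-acetoxyphenylboronic acid, catalysed by Pd(OCOCF3)2 and the tert-butyl pyridine-oxazoline ligand enantiomer that delivers the 2S product (NH4PF6, H2O, ClCH2CH2Cl, 60 °C), returns the route at 28.

Steps 11 to 13 are replaced.

**Step 1.** Facial discrimination of a small, α-branched enal by the phosphoric acid may be insufficient, or of the opposite sense. The fallback sets the carbinol by epoxide chemistry. It sets out from 1. Corey–Chaykovsky methylenation (Me3S+ I−, NaH, DMSO/THF) gives racemic 2-(prop-1-en-2-yl)oxirane F14. Hydrolytic kinetic resolution with (S,S)-N,N'-bis(3,5-di-tert-butylsalicylidene)-1,2-cyclohexanediaminocobalt acetate (trivalent cobalt; the enantiomer expected, by analogy with alkyl oxiranes, to hydrolyse the R epoxide) and 0.55 equiv of water leaves (2S)-2-(prop-1-en-2-yl)oxirane F15. Opening at the terminal carbon with lithium acetylide–ethylenediamine complex in DMSO returns the route at 3.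

## Further compounds

F1 | step 7 | 2-[(2R)-2-(tert-butyldimethylsilyloxy)-3-methylbut-3-enyl]-3-hydroxycyclobut-2-en-1-one | C=C(C)[C@H](O[Si](C)(C)C(C)(C)C)CC1=C(O)CC1=O
F2 | step 7 | 2-[(2R)-2-(tert-butyldimethylsilyloxy)-3-methylbut-3-enyl]-3-(methoxymethoxy)cyclobut-2-en-1-one | C=C(C)[C@H](O[Si](C)(C)C(C)(C)C)CC1=C(OCOC)CC1=O
F3 | step 7 | 4-[(2R)-2-(tert-butyldimethylsilyloxy)-3-methylbut-3-enyl]-5-(methoxymethoxy)-2-(3-methylbut-2-enyl)-3-(triisopropylsilyloxy)phenol | C=C(C)[C@H](O[Si](C)(C)C(C)(C)C)Cc1c(O[Si](C(C)C)(C(C)C)C(C)C)c(CC=C(C)C)c(O)cc1OCOC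
F4 | step 7 | allyl (3S)-3-(4-acetoxyphenyl)-3-{4-[(2R)-2-(tert-butyldimethylsilyloxy)-3-methylbut-3-enyl]-5-(methoxymethoxy)-2-(3-methylbut-2-enyl)-3-(triisopropylsilyloxy)phenoxy}propanoate | C=C(C)[C@H](O[Si](C)(C)C(C)(C)C)Cc1c(O[Si](C(C)C)(C(C)C)C(C)C)c(CC=C(C)C)c(O[C@@H](CC(=O)OCC=C)c2ccc(OC(C)=O)cc2)cc1OCOC
F5 | step 7 | (3S)-3-(4-acetoxyphenyl)-3-{4-[(2R)-2-(tert-butyldimethylsilyloxy)-3-methylbut-3-enyl]-5-(methoxymethoxy)-2-(3-methylbut-2-enyl)-3-(triisopropylsilyloxy)phenoxy}propanoic acid | C=C(C)[C@H](O[Si](C)(C)C(C)(C)C)Cc1c(O[Si](C(C)C)(C(C)C)C(C)C)c(CC=C(C)C)c(O[C@@H](CC(=O)O)c2ccc(OC(C)=O)cc2)cc1OCOC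
F6 | step 7 | (2S)-2-(4-acetoxyphenyl)-6-[(2R)-2-(tert-butyldimethylsilyloxy)-3-methylbut-3-enyl]-5-(methoxymethoxy)-8-(3-methylbut-2-enyl)-7-(triisopropylsilyloxy)chroman-4-one | C=C(C)[C@H](O[Si](C)(C)C(C)(C)C)Cc1c(O[Si](C(C)C)(C(C)C)C(C)C)c(CC=C(C)C)c2c(c1OCOC)C(=O)C[C@@H](c1ccc(OC(C)=O)cc1)O2
F7 | step 7 | (2S)-2-(4-acetoxyphenyl)-6-[(2R)-2-(tert-butyldimethylsilyloxy)-3-methylbut-3-enyl]-5-hydroxy-8-(3-methylbut-2-enyl)-7-(triisopropylsilyloxy)chroman-4-one | C=C(C)[C@H](O[Si](C)(C)C(C)(C)C)Cc1c(O[Si](C(C)C)(C(C)C)C(C)C)c(CC=C(C)C)c2c(c1O)C(=O)C[C@@H](c1ccc(OC(C)=O)cc1)O2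
F8 | step 11 | (3R)-3-(4-acetoxyphenyl)-3-hydroxypropanoic acid | OC(=O)C[C@@H](O)c1ccc(OC(C)=O)cc1
F9 | step 11 | (4R)-4-(4-acetoxyphenyl)oxetan-2-one | O=C1C[C@H](c2ccc(OC(C)=O)cc2)O1
F10 | step 13 | 3-[(2R)-2-(tert-butyldimethylsilyloxy)-3-methylbut-3-enyl]-6-hydroxy-5-(3-methylbut-2-enyl)-2,4-bis(triisopropylsilyloxy)benzaldehyde | C=C(C)[C@H](O[Si](C)(C)C(C)(C)C)Cc1c(O[Si](C(C)C)(C(C)C)C(C)C)c(CC=C(C)C)c(O)c(C=O)c1O[Si](C(C)C)(C(C)C)C(C)C
F11 | step 13 | 1-{3-[(2R)-2-(tert-butyldimethylsilyloxy)-3-methylbut-3-enyl]-6-hydroxy-5-(3-methylbut-2-enyl)-2,4-bis(triisopropylsilyloxy)phenyl}prop-2-yn-1-ol (both carbinol epimers) | C=C(C)[C@H](O[Si](C)(C)C(C)(C)C)Cc1c(O[Si](C(C)C)(C(C)C)C(C)C)c(CC=C(C)C)c(O)c(C(O)C#C)c1O[Si](C(C)C)(C(C)C)C(C)C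
F12 | step 13 | 1-{3-[(2R)-2-(tert-butyldimethylsilyloxy)-3-methylbut-3-enyl]-6-hydroxy-5-(3-methylbut-2-enyl)-2,4-bis(triisopropylsilyloxy)phenyl}prop-2-yn-1-one | C=C(C)[C@H](O[Si](C)(C)C(C)(C)C)Cc1c(O[Si](C(C)C)(C(C)C)C(C)C)c(CC=C(C)C)c(O)c(C(=O)C#C)c1O[Si](C(C)C)(C(C)C)C(C)C
F13 | step 13 | 6-[(2R)-2-(tert-butyldimethylsilyloxy)-3-methylbut-3-enyl]-8-(3-methylbut-2-enyl)-5,7-bis(triisopropylsilyloxy)-4H-chromen-4-one | C=C(C)[C@H](O[Si](C)(C)C(C)(C)C)Cc1c(O[Si](C(C)C)(C(C)C)C(C)C)c(CC=C(C)C)c2occc(=O)c2c1O[Si](C(C)C)(C(C)C)C(C)C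
F14 | step 1 | racemic 2-(prop-1-en-2-yl)oxirane | C=C(C)C1CO1
F15 | step 1 | (2S)-2-(prop-1-en-2-yl)oxirane | C=C(C)[C@H]1CO1
A1 | alternative 1 | (2S)-2-(4-acetoxyphenyl)-5,7-bis(tert-butyldimethylsilyloxy)-6-[(2R)-2-(tert-butyldimethylsilyloxy)-3-methylbut-3-enyl]-8-(3-methylbut-2-enyl)chroman-4-one | C=C(C)[C@H](O[Si](C)(C)C(C)(C)C)Cc1c(O[Si](C)(C)C(C)(C)C)c(CC=C(C)C)c2c(c1O[Si](C)(C)C(C)(C)C)C(=O)C[C@@H](c1ccc(OC(C)=O)cc1)O2
A2 | alternative 1 | (3S)-3-(4-acetoxyphenyl)-3-{3,5-bis(tert-butyldimethylsilyloxy)-4-[(2R)-2-(tert-butyldimethylsilyloxy)-3-methylbut-3-enyl]-2-(3-methylbut-2-enyl)phenoxy}propanoic acid | C=C(C)[C@H](O[Si](C)(C)C(C)(C)C)Cc1c(O[Si](C)(C)C(C)(C)C)c(CC=C(C)C)c(O[C@@H](CC(=O)O)c2ccc(OC(C)=O)cc2)cc1O[Si](C)(C)C(C)(C)C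
A3 | alternative 2 | (2S)-6-[(2R)-2-(tert-butyldimethylsilyloxy)-3-methylbut-3-enyl]-5,7-dihydroxy-2-[4-(methoxymethoxy)phenyl]-8-(3-methylbut-2-enyl)chroman-4-one | C=C(C)[C@H](O[Si](C)(C)C(C)(C)C)Cc1c(O)c(CC=C(C)C)c2c(c1O)C(=O)C[C@@H](c1ccc(OCOC)cc1)O2
A4 | alternative 2 | methyl 2-[(2R)-2-(tert-butyldimethylsilyloxy)-3-methylbut-3-enyl]-4-{(2S)-2-[4-(methoxymethoxy)phenyl]-4-oxo-3,4-dihydro-2H-pyran-6-yl}-7-methyl-3-oxooct-6-enoate | COC(=O)C(C[C@@H](O[Si](C)(C)C(C)(C)C)C(C)=C)C(=O)C(CC=C(C)C)C1=CC(=O)C[C@@H](c2ccc(OCOC)cc2)O1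
A5 | alternative 3 | (2S)-2,4-cis-5,7-bis(tert-butyldimethylsilyloxy)-6-[(2R)-2-(tert-butyldimethylsilyloxy)-3-methylbut-3-enyl]-2-[4-(tert-butyldimethylsilyloxy)phenyl]-4-methoxy-8-(3-methylbut-2-enyl)chromane | C=C(C)[C@H](O[Si](C)(C)C(C)(C)C)Cc1c(O[Si](C)(C)C(C)(C)C)c(CC=C(C)C)c2c(c1O[Si](C)(C)C(C)(C)C)[C@@H](OC)C[C@@H](c1ccc(O[Si](C)(C)C(C)(C)C)cc1)O2
A6 | alternative 3 | 2,4-bis(tert-butyldimethylsilyloxy)-3-[(2R)-2-(tert-butyldimethylsilyloxy)-3-methylbut-3-enyl]-6-hydroxy-5-(3-methylbut-2-enyl)benzaldehyde | C=C(C)[C@H](O[Si](C)(C)C(C)(C)C)Cc1c(O[Si](C)(C)C(C)(C)C)c(CC=C(C)C)c(O)c(C=O)c1O[Si](C)(C)C(C)(C)C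
A7 | alternative 3 | tert-butyldimethyl(4-vinylphenoxy)silane | C=Cc1ccc(O[Si](C)(C)C(C)(C)C)cc1
A8 | alternative 3 | trimethyl orthoformate | COC(OC)OC
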